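The C6–O/C7–isopropyl pair on the (1(10)Z,4Z)-cyclodecadiene (germacrane numbering) is read as a masked homoallylic alcohol, O–C6–C7–C11(=C12). That is the retron of a [2,3]-Wittig shift. Cutting C6–C7 and tying C12 to the C6 oxygen turns the ten-membered carbocycle into a relaxed 13-membered propargyl (Z)-allyl ether. In one operation a chiral lithium amide contracts this ring. The carbocycle closes, C6–C7 forms, both stereocentres are set as a group, and the isopropenyl precursor of the isopropyl group appears. The C4≡C5 alkyne directs lithiation and later gives the 4Z-alkene by syn methylmetalation. Nerol supplies the 1(10)Z-alkene.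

Key step: step 8

Assumption 1: the SMILES is read literally. Both trisubstituted ring alkenes are Z (ring carbons cis), the ester carbon is R and the isopropyl carbon is S. On a flat ring drawing O and isopropyl are cis.

Assumption 2: the Why lines use germacrane numbering (ring C1–C10, isopropyl C11–C13, C14 on C10, C15 on C4), and the names use IUPAC locants. The carbinol descriptor runs R (14), S (16), R (17) only because CIP ranks change. No bond to that carbon is broken.

Step 1
Reactants: 1 nerol
Product: 2 neryl chloride, (2Z)-1-chloro-3,7-dimethylocta-2,6-diene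
Conditions: PPh3, CCl4, reflux
Reagents that add atoms: tetrachloromethane ClC(Cl)(Cl)Cl
Why: Appel chlorination replaces the primary allylic OH by SN2 attack of chloride on the oxyphosphonium ion, which should leave the Z-alkene and the allylic position unchanged.

Step 2
Reactants: 2 neryl chloride
Product: 3 (4Z)-6-chloro-4-methylhex-4-enal
Conditions: O3 (1 equiv, dye end point), CH2Cl2, −78 °C; then Me2S, −78 °C → rt
Reagents that add atoms: ozone [O-][O+]=O
Why: Chemoselective ozonolysis with reductive work-up, in which the electron-rich isopropylidene alkene should react well before the alkene deactivated by the allylic chlorine.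

Step 3
Reactants: 3 (4Z)-6-chloro-4-methylhex-4-enal; 4 ethyl 2-[bis(2,2,2-trifluoroethoxy)phosphoryl]propanoate
Product: 5 ethyl (2Z,6Z)-8-chloro-2,6-dimethylocta-2,6-dienoate
Conditions: KHMDS, 18-crown-6, THF, −78 °C
Reagents that add atoms: none
Why: Still–Gennari variant of the Horner–Wadsworth–Emmons olefination, whose fast irreversible elimination from the kinetic adduct should give the (Z)-2-methyl enoate (C8 cis to C12), while at −78 °C the aldehyde should outrun the allylic chloride as electrophile.

Step 4
Reactants: 5 ethyl (2Z,6Z)-8-chloro-2,6-dimethylocta-2,6-dienoate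
Product: 6 (2Z,6Z)-8-chloro-2,6-dimethylocta-2,6-dien-1-ol
Conditions: DIBAL-H (2.3 equiv), CH2Cl2, −78 °C; Rochelle salt
Reagents that add atoms: none
Why: 1,2-Reduction of an enoate with DIBAL-H at low temperature, conditions under which an allylic chloride and both alkene geometries should persist.

Step 5
Reactants: 6 (2Z,6Z)-8-chloro-2,6-dimethylocta-2,6-dien-1-ol; 7 but-2-yne
Product: 9 (2Z,6Z)-2,6-dimethyldodeca-2,6-dien-10-yn-1-ol, via 1-lithiobut-2-yne 8 (not isolated)
Conditions: 7, n-BuLi, TMEDA, THF, −78 → 0 °C; then 6 (0.45 equiv), −78 → 0 °C; H2O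
Reagents that add atoms: none
Why: SN2 alkylation of a propargyllithium by a primary allylic chloride (1,5-enyne synthesis), in which the first equivalent only deprotonates the OH, attack through the unhindered CH2 terminus should favour alkyne over allene, and the trisubstituted γ-carbon disfavours SN2′.

Step 6
Reactants: 9 (2Z,6Z)-2,6-dimethyldodeca-2,6-dien-10-yn-1-ol; 10 1-bromobut-2-yne
Product: 11 (2Z,6Z)-1-(but-2-yn-1-yloxy)-2,6-dimethyldodeca-2,6-dien-10-yne
Conditions: NaH, TBAI (cat.), THF–DMF, 0 °C → rt
Reagents that add atoms: none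
Why: Williamson ether synthesis, in which the sodium alkoxide displaces bromide from the unhindered propargylic bromide and sodium hydride is too weak a base to metalate the ether that forms.

Step 7
Reactants: 11 (2Z,6Z)-1-(but-2-yn-1-yloxy)-2,6-dimethyldodeca-2,6-dien-10-yne
Product: 12 (3Z,7Z)-3,7-dimethyl-1-oxacyclotrideca-3,7-dien-11-yne
Conditions: Mo(≡CC6H4-4-OMe)(OSiPh3)3 (10 mol %), MS 5 Å, toluene (2 mM), rt → 60 °C
Reagents that add atoms: none
Why: Ring-closing alkyne metathesis, in which the alkylidyne exchanges only the two methyl-capped alkynes, ignores the trisubstituted alkenes and the ether, and is driven to the 13-membered cycloalkyne by uptake of but-2-yne in the sieves at high dilution.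

Step 8
Reactants: 12 (3Z,7Z)-3,7-dimethyl-1-oxacyclotrideca-3,7-dien-11-yne
Product: 14 (1R,6Z,10S)-7-methyl-10-(prop-1-en-2-yl)cyclodec-6-en-2-yn-1-ol, via 13-lithio ether 13 (not isolated)
Conditions: C2-symmetric bis(1-phenylethyl)amine (the enantiomer that gives the (1R,10S) product), n-BuLi, THF, 0 °C; then 12, −35 → −20 °C; H2O
Reagents that add atoms: none
Why: The amide removes one of the two enantiotopic hydrogens at C6, the only position acidified by both the ether oxygen and the alkyne, and lithio ether 13 undergoes a concerted suprafacial [2,3]-sigmatropic shift through a five-membered envelope (C6, O, C12, C11, C7) in which C6–C7 forms as O–C12 breaks. The closest known reaction type is the [2,3]-Wittig ring contraction of 13-membered propargyl allyl ethers induced by chiral lithium amides. The ten-membered carbocycle is closed transannularly by a 13 → 10 contraction that leaves C11(=C12)C13 outside the ring as the isopropenyl group and the oxygen as the C6 alkoxide, so the entropic cost of a ten-membered C–C cyclisation has already been paid in the easier 13-membered ring. C6 is controlled by the base (abstraction of the pro-S hydrogen and C–C bond formation anti to lithium should give 6R; whichever amine antipode removes that hydrogen is taken, and both are equally available), and C7 is controlled by the Z geometry of C7=C11 with the alkynyl group exo on the envelope (Z → syn), which places OH and isopropenyl cis on the ring. The rigid C6–C5≡C4–C3 rod should reinforce this, because only in the exo/Z arrangement do C3 and C8 come close enough for the short bridge C2–C1=C10–C9 with its Z-alkene to span the gap. The step needs regioselective lithiation (secured by the alkyne, since a lithium amide should not touch the merely allylic C12–H), [2,3] over [1,2] shift (secured by the low temperature and the pre-aligned allyl unit) and an untouched C1=C10 geometry (it is a spectator).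

Step 9
Reactants: 14 (1R,6Z,10S)-7-methyl-10-(prop-1-en-2-yl)cyclodec-6-en-2-yn-1-ol
Product: 16 (1S,2Z,6Z,10S)-3,7-dimethyl-10-(prop-1-en-2-yl)cyclodeca-2,6-dien-1-ol, via alkenylmagnesium alkoxide 15 (not isolated)
Conditions: MeMgBr (5 equiv), Fe(acac)3 (15 mol %), THF, 0 °C → rt; then H2O
Reagents that add atoms: methylmagnesium bromide C[Mg]Br
Why: Alkoxide-directed iron-catalysed carbomagnesiation of a propargylic alcohol, a syn addition that delivers methyl to the alkyne carbon remote from the alkoxide (C4), so that protonolysis of the C5–Mg bond leaves C3 and C6 cis, the 4Z geometry that a syn addition to a cycloalkyne must give.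

Step 10
Reactants: 16 (1S,2Z,6Z,10S)-3,7-dimethyl-10-(prop-1-en-2-yl)cyclodeca-2,6-dien-1-ol
Product: 17 (1R,2Z,6Z,10S)-3,7-dimethyl-10-(propan-2-yl)cyclodeca-2,6-dien-1-ol
Conditions: H2 (1 atm), RhCl(PPh3)3 (5 mol %), toluene, rt
Reagents that add atoms: none
Why: Homogeneous hydrogenation with Wilkinson's catalyst, which discriminates by alkene substitution so that the 1,1-disubstituted isopropenyl group should be saturated while both trisubstituted ring alkenes and both stereocentres stay untouched.

Step 11
Reactants: 17 (1R,2Z,6Z,10S)-3,7-dimethyl-10-(propan-2-yl)cyclodeca-2,6-dien-1-ol; 18 4-acetoxy-3-methoxybenzoic acid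
Product: 19 (1R,2Z,6Z,10S)-3,7-dimethyl-10-(propan-2-yl)cyclodeca-2,6-dien-1-yl 4-acetoxy-3-methoxybenzoate
Conditions: DCC, DMAP, CH2Cl2, 0 °C → rt
Reagents that add atoms: none
Why: Steglich esterification activates the acid under neutral conditions that avoid ionisation of the allylic alcohol, and since the C6–O bond is not broken the configuration is kept.

Step 12
Reactants: 19 (1R,2Z,6Z,10S)-3,7-dimethyl-10-(propan-2-yl)cyclodeca-2,6-dien-1-yl 4-acetoxy-3-methoxybenzoate
Product: 20 (1R,2Z,6Z,10S)-3,7-dimethyl-10-(propan-2-yl)cyclodeca-2,6-dien-1-yl 4-hydroxy-3-methoxybenzoate (target)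
Conditions: K2CO3 (cat.), MeOH, 0 °C
Reagents that add atoms: none
Why: Chemoselective base-catalysed methanolysis (transesterification), in which the aryl acetate has the far better leaving group and less hindrance than the secondary allylic benzoate, so only the phenol should be released.

Compound list
1 | nerol, (2Z)-3,7-dimethylocta-2,6-dien-1-ol | CC(C)=CCC/C(C)=C\CO | starting material
2 | neryl chloride, (2Z)-1-chloro-3,7-dimethylocta-2,6-diene | CC(C)=CCC/C(C)=C\CCl | intermediate
3 | (4Z)-6-chloro-4-methylhex-4-enal | O=CCC/C(C)=C\CCl | intermediate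
4 | ethyl 2-[bis(2,2,2-trifluoroethoxy)phosphoryl]propanoate | CCOC(=O)C(C)P(=O)(OCC(F)(F)F)OCC(F)(F)F | starting material
5 | ethyl (2Z,6Z)-8-chloro-2,6-dimethylocta-2,6-dienoate | CCOC(=O)/C(C)=C\CC/C(C)=C\CCl | intermediate
6 | (2Z,6Z)-8-chloro-2,6-dimethylocta-2,6-dien-1-ol | OC/C(C)=C\CC/C(C)=C\CCl | intermediate
7 | but-2-yne | CC#CC | starting material
8 | 1-lithiobut-2-yne | [Li]CC#CC | intermediate
9 | (2Z,6Z)-2,6-dimethyldodeca-2,6-dien-10-yn-1-ol | OC/C(C)=C\CC/C(C)=C\CCC#CC | intermediate
10 | 1-bromobut-2-yne | CC#CCBr | starting material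
11 | (2Z,6Z)-1-(but-2-yn-1-yloxy)-2,6-dimethyldodeca-2,6-dien-10-yne | CC#CCOC/C(C)=C\CC/C(C)=C\CCC#CC | intermediate
12 | (3Z,7Z)-3,7-dimethyl-1-oxacyclotrideca-3,7-dien-11-yne | C1C#CCC/C=C(/C)CC/C=C(/C)CO1 | intermediate
13 | (13S)-13-lithio derivative of 12 (lithium on the propargylic OCH carbon) | O1[C@@H]([Li])C#CCC/C=C(/C)CC/C=C(/C)C1 | intermediate
14 | (1R,6Z,10S)-7-methyl-10-(prop-1-en-2-yl)cyclodec-6-en-2-yn-1-ol | O[C@H]1C#CCC/C=C(/C)CC[C@H]1C(C)=C | intermediate
15 | bromomagnesium alkoxide of 16 carrying MgBr on C2, cis to the new methyl group | Br[Mg]O[C@H]1/C([Mg]Br)=C(/C)CC/C=C(/C)CC[C@H]1C(C)=C | intermediate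
16 | (1S,2Z,6Z,10S)-3,7-dimethyl-10-(prop-1-en-2-yl)cyclodeca-2,6-dien-1-ol | O[C@H]1/C=C(/C)CC/C=C(/C)CC[C@H]1C(C)=C | intermediate
17 | (1R,2Z,6Z,10S)-3,7-dimethyl-10-(propan-2-yl)cyclodeca-2,6-dien-1-ol | O[C@H]1/C=C(/C)CC/C=C(/C)CC[C@H]1C(C)C | intermediate
18 | 4-acetoxy-3-methoxybenzoic acid | CC(=O)Oc1ccc(cc1OC)C(=O)O | starting material
19 | (1R,2Z,6Z,10S)-3,7-dimethyl-10-(propan-2-yl)cyclodeca-2,6-dien-1-yl 4-acetoxy-3-methoxybenzoate | COc1cc(C(=O)O[C@H]2/C=C(/C)CC/C=C(/C)CC[C@H]2C(C)C)ccc1OC(C)=O | intermediate
20 | (1R,2Z,6Z,10S)-3,7-dimethyl-10-(propan-2-yl)cyclodeca-2,6-dien-1-yl 4-hydroxy-3-methoxybenzoate | COc1cc(C(=O)O[C@H]2/C=C(/C)CC/C=C(/C)CC[C@H]2C(C)C)ccc1O | target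

Total step count: 12
Longest linear sequence: 12 steps (1 → 20)

Steps most likely to fail

**Step 8.**
- Risk: incomplete discrimination between the two enantiotopic C6 hydrogens would erode enantiomeric purity, and partial passage through an endo envelope would erode diastereomeric purity. A competing [1,2]-shift or isomerisation to an allenyl ether would cost material.
- Fallback: it sets out from 12 and takes the absolute configuration from an enzyme instead of the base.
- Rearrangement with n-BuLi in THF at −78 °C should give 14 together with its mirror image (1S,6Z,10R)-7-methyl-10-(prop-1-en-2-yl)cyclodec-6-en-2-yn-1-ol F1.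
- A lipase-catalysed kinetic resolution follows (immobilised Candida antarctica lipase B, vinyl acetate, MTBE). By the empirical size rule for secondary alcohols, the slim alkynyl side is the medium group and the branched C7 side is the large group.
- The lipase should therefore acetylate F1 to (1S,6Z,10R)-7-methyl-10-(prop-1-en-2-yl)cyclodec-6-en-2-yn-1-yl acetate F2 and leave 14.
- The route is rejoined at 14 after chromatography. The same resolution can polish scalemic material from step 8.

**Step 9.**
- Risk: sluggish or regiochemically unselective carbometalation of the hindered ring alkyne, or reduction of the alkyne by low-valent iron, would lower the return of the 4Z-alkene.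
- Fallback: it sets out from 14 and replaces carbometalation by hydrometalation and cross-coupling.
- Syn hydrozirconation with the Schwartz reagent (3 equiv, THF, rt) should place zirconium on C4, away from the branched carbinol.
- Iodinolysis should then give (1R,2E,6Z,10S)-3-iodo-7-methyl-10-(prop-1-en-2-yl)cyclodeca-2,6-dien-1-ol F3.
- Negishi coupling with MeZnCl and Pd(PPh3)4 in THF, with retention of geometry, comes back to the route at 16.

**Step 7.**
- Risk: oligomerisation instead of ring closure, or deactivation of the alkylidyne by the propargylic ether, would starve the key step of substrate.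
- Fallback: it sets out from 6 and closes the ring at the C–O bond instead of the alkyne.
- Silylation (TBSCl, imidazole) should give tert-butyl{[(2Z,6Z)-8-chloro-2,6-dimethylocta-2,6-dien-1-yl]oxy}dimethylsilane F4.
- Alkylation of 1,3-dilithiopropyne and trapping of the acetylide with paraformaldehyde should give (6Z,10Z)-12-[(tert-butyldimethylsilyl)oxy]-7,11-dimethyldodeca-6,10-dien-2-yn-1-ol F5.
- MsCl, Et3N and LiCl should give tert-butyl{[(2Z,6Z)-12-chloro-2,6-dimethyldodeca-2,6-dien-10-yn-1-yl]oxy}dimethylsilane F6.
- HF·pyridine should give (2Z,6Z)-12-chloro-2,6-dimethyldodeca-2,6-dien-10-yn-1-ol F7.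
- Intramolecular Williamson etherification (NaH, TBAI, THF, high dilution) comes back to the route at 12.

Further compounds
F1 | step 8 | (1S,6Z,10R)-7-methyl-10-(prop-1-en-2-yl)cyclodec-6-en-2-yn-1-ol | O[C@@H]1C#CCC/C=C(/C)CC[C@@H]1C(C)=C
F2 | step 8 | (1S,6Z,10R)-7-methyl-10-(prop-1-en-2-yl)cyclodec-6-en-2-yn-1-yl acetate | CC(=O)O[C@@H]1C#CCC/C=C(/C)CC[C@@H]1C(C)=C
F3 | step 9 | (1R,2E,6Z,10S)-3-iodo-7-methyl-10-(prop-1-en-2-yl)cyclodeca-2,6-dien-1-ol | O[C@H]1/C=C(/I)CC/C=C(/C)CC[C@H]1C(C)=C
F4 | step 7 | tert-butyl{[(2Z,6Z)-8-chloro-2,6-dimethylocta-2,6-dien-1-yl]oxy}dimethylsilane | CC(C)(C)[Si](C)(C)OC/C(C)=C\CC/C(C)=C\CCl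
F5 | step 7 | (6Z,10Z)-12-[(tert-butyldimethylsilyl)oxy]-7,11-dimethyldodeca-6,10-dien-2-yn-1-ol | OCC#CCC/C=C(/C)CC/C=C(/C)CO[Si](C)(C)C(C)(C)C
F6 | step 7 | tert-butyl{[(2Z,6Z)-12-chloro-2,6-dimethyldodeca-2,6-dien-10-yn-1-yl]oxy}dimethylsilane | ClCC#CCC/C=C(/C)CC/C=C(/C)CO[Si](C)(C)C(C)(C)C
F7 | step 7 | (2Z,6Z)-12-chloro-2,6-dimethyldodeca-2,6-dien-10-yn-1-ol | ClCC#CCC/C=C(/C)CC/C=C(/C)CO
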